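## Retrosynthetic overview

1. The acetate comes from the C4 alcohol; the γ-lactone is formed last by Pd/CO carbonylative lactonisation of a C1 enol triflate onto the C19 hydroxyl (C1–C18 bond).
2. The C1 ketone sits in a (6E)-cyclononene that is formed first, by intramolecular B-alkyl Suzuki coupling (C7–C8) of an (E)-alkenyl iodide with a terminal vinyl group.
3. The seco compound comes from the key intermolecular Evans syn-aldol of a chiral N-acyl oxazolidinone with acrolein (C1–C2 bond); it sets C2 and delivers both the C1 oxygen and the C8=C9 vinyl group.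
4. The acyl partner comes from catalytic asymmetric propargylation of a C4 aldehyde (sets C4) and carboalumination/iodination; C3 is set by Evans alkylation of the N-citronelloyl oxazolidinone with tert-butyl bromoacetate.
5. C10 is taken from (R)-citronellic acid; ring order is nine-membered carbocycle (step 13), then butyrolactone (step 19).

Convention (one line): ring compounds use xenicane locants (ring C1–C9; C1 becomes the alkylidene carbon, C2 is the ring-fusion CH bearing C19H2O, C3 bears the C10 side chain, C4 is CH–O, C6 bears CH3, C18 is the lactone C=O); TBS = tert-butyldimethylsilyl; all numbered starting materials are bought.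

## Route

Step 1
Reactants: 1 (R)-citronellic acid; 2 (R)-4-benzyloxazolidin-2-one
Product: 4 (4R)-4-benzyl-3-[(3R)-3,7-dimethyloct-6-enoyl]oxazolidin-2-one, via mixed pivalic anhydride 3 (not isolated)
Conditions: PivCl, Et3N, THF, −20 °C; then 2, LiCl, rt
Reagents that add atoms: none
Why: N-acylation of the oxazolidinone through the mixed anhydride installs the Evans auxiliary without strong base; C10 is carried in unchanged from (R)-citronellic acid.

Step 2
Reactants: 4 N-citronelloyl oxazolidinone; 5 tert-butyl bromoacetate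
Product: 7 tert-butyl (3R,4R)-3-{[(4R)-4-benzyl-2-oxooxazolidin-3-yl]carbonyl}-4,8-dimethylnon-7-enoate, via sodium Z-enolate 6 (not isolated)
Conditions: NaHMDS, THF, −78 °C; then 5, −78 → −40 °C
Reagents that add atoms: none
Why: Evans asymmetric alkylation: the chelated Z-enolate is attacked on the face away from the benzyl group, which sets C3 (the (R)-auxiliary gives the required sense, the reverse of the known (S)-auxiliary/allyl iodide outcome).

Step 3
Reactants: 7 alkylated imide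
Product: 8 tert-butyl (3R,4R)-3-(hydroxymethyl)-4,8-dimethylnon-7-enoate
Conditions: LiBH4, THF, 0 °C → rt
Reagents that add atoms: none
Why: Reductive removal of the auxiliary; LiBH4 reduces the activated imide carbonyl and leaves the hindered tert-butyl ester.

Step 4
Reactants: 8 primary alcohol
Product: 9 tert-butyl (3R,4R)-3-formyl-4,8-dimethylnon-7-enoate
Conditions: Dess–Martin periodinane, CH2Cl2, 0 °C → rt
Reagents that add atoms: none
Why: Dess–Martin oxidation is non-basic, so the α-stereocentre C3 is not epimerised; the aldehyde is used at once.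

Step 5
Reactants: 9 aldehyde; 10 allenylboronic acid pinacol ester
Product: 11 tert-butyl (3R,4R)-3-[(1R)-1-hydroxybut-3-yn-1-yl]-4,8-dimethylnon-7-enoate
Conditions: (R)-TRIP (10 mol%), 4 Å MS, toluene, −20 → 0 °C; aqueous work-up
Reagents that add atoms: none
Why: Chiral phosphoric acid-catalysed carbonyl propargylation (SE2' allenylboration through a closed six-membered transition state); (R)-TRIP is expected to direct Re-face attack to give 4R, the same sense as Felkin–Anh control from C3 (matched).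

Step 6
Reactants: 11 homopropargylic alcohol
Product: 12 tert-butyl (3R,4R)-3-[(1R)-1-(tert-butyldimethylsilyloxy)but-3-yn-1-yl]-4,8-dimethylnon-7-enoate
Conditions: TBSOTf, 2,6-lutidine, CH2Cl2, −78 → 0 °C
Reagents that add atoms: tert-butyldimethylsilyl triflate, CC(C)(C)[Si](C)(C)OS(=O)(=O)C(F)(F)F
Why: Silyl triflate silylation protects the hindered secondary alcohol and blocks γ-lactonisation onto the ester.

Step 7
Reactants: 12 silyl ether alkyne
Product: 14 tert-butyl (3R,4R)-3-[(1R,3E)-1-(tert-butyldimethylsilyloxy)-4-iodo-3-methylbut-3-en-1-yl]-4,8-dimethylnon-7-enoate, via E-alkenyl dimethylalane 13 (not isolated)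
Conditions: Me3Al, Cp2ZrCl2 (25 mol%), CH2Cl2, 0 °C → rt; then I2, THF, −30 → 0 °C
Reagents that add atoms: trimethylaluminium, C[Al](C)C; iodine, II
Why: Negishi zirconium-catalysed carboalumination adds Me and Al syn with Al on the terminal carbon, and iodinolysis with retention gives the (E)-trisubstituted alkenyl iodide.

Step 8
Reactants: 14 alkenyl iodide tert-butyl ester
Product: 16 (3R,4R)-3-[(1R,3E)-1-(tert-butyldimethylsilyloxy)-4-iodo-3-methylbut-3-en-1-yl]-4,8-dimethylnon-7-enoic acid, via trimethylsilyl ester 15 (not isolated)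
Conditions: TMSOTf, 2,6-lutidine, CH2Cl2, 0 °C; then pH 5 aqueous buffer
Reagents that add atoms: none
Why: Buffered silyl triflate cleavage of the tert-butyl ester to the silyl ester, hydrolysed on work-up, avoids protic acid and so spares the TBS ether and the acid-sensitive trisubstituted alkene.

Step 9
Reactants: 16 carboxylic acid; 17 (S)-4-benzyloxazolidin-2-one
Product: 19 (4S)-4-benzyl-3-{(3R,4R)-3-[(1R,3E)-1-(tert-butyldimethylsilyloxy)-4-iodo-3-methylbut-3-en-1-yl]-4,8-dimethylnon-7-enoyl}oxazolidin-2-one, via mixed pivalic anhydride 18 (not isolated)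
Conditions: PivCl, Et3N, THF, −20 °C; then 17, LiCl, rt
Reagents that add atoms: none
Why: Mixed-anhydride N-acylation installs the second auxiliary without organolithium base, so the alkenyl iodide is untouched.

Step 10 (key step)
Reactants: 19 N-acyl (S)-oxazolidinone; 20 acrolein
Product: 22 (4S)-4-benzyl-3-{(2S,3S,4R)-2-[(1R)-1-hydroxyprop-2-en-1-yl]-3-[(1R,3E)-1-(tert-butyldimethylsilyloxy)-4-iodo-3-methylbut-3-en-1-yl]-4,8-dimethylnon-7-enoyl}oxazolidin-2-one, via Z-dibutylboron enolate 21 (not isolated)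
Conditions: Bu2BOTf, i-Pr2NEt, CH2Cl2, −78 → 0 °C; then 20, −78 → 0 °C; then pH 7 buffer, MeOH, H2O2, 0 °C
Reagents that add atoms: none
Why: Intermolecular Evans syn-aldol (Z-boron enolate, Zimmerman–Traxler chair, auxiliary dipole-opposed) forms C1–C2, sets C2 under auxiliary control, and brings in the C1 oxygen and the C8=C9 vinyl group; the carbinol centre is defined but removed later.

Step 11
Reactants: 22 syn-aldol adduct
Product: 23 (2R,3S,4R)-2-[(1R)-1-hydroxyprop-2-en-1-yl]-3-[(1R,3E)-1-(tert-butyldimethylsilyloxy)-4-iodo-3-methylbut-3-en-1-yl]-4,8-dimethylnon-7-en-1-ol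
Conditions: LiBH4, THF, 0 °C
Reagents that add atoms: none
Why: Reductive cleavage of the auxiliary gives the 1,3-diol; the alkenyl iodide and silyl ether are inert to borohydride.

Step 12
Reactants: 23 1,3-diol
Product: 24 (4R,5R)-5-[(1E,4R,5S,6R)-4-(tert-butyldimethylsilyloxy)-1-iodo-2,6,10-trimethylundeca-1,9-dien-5-yl]-2,2-dimethyl-4-vinyl-1,3-dioxane
Conditions: 2,2-dimethoxypropane, PPTS (cat.), CH2Cl2, rt
Reagents that add atoms: 2,2-dimethoxypropane, COC(C)(C)OC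
Why: Acid-catalysed acetalisation ties O1 and O19 into the favoured six-membered acetonide.

Step 13
Reactants: 24 acetonide
Product: 26 (1R,2R,3S,4R,6E)-cyclononene acetonide, via B-alkyl-9-BBN 25 (not isolated)
Conditions: 9-BBN, THF, 0 °C → rt; then syringe-pump addition to Pd(dppf)Cl2 (20 mol%), AsPh3, Cs2CO3, THF/DMF/H2O, 50 °C, 2 mM
Reagents that add atoms: none
Why: 9-BBN hydroborates only the monosubstituted alkene, and the intramolecular B-alkyl Suzuki–Miyaura coupling under high dilution closes the nine-membered ring with retention of the iodide geometry (6E).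

Step 14
Reactants: 26 macrocyclic acetonide
Product: 27 (1R,2R,3S,4R,6E)-4-(tert-butyldimethylsilyloxy)-2-(hydroxymethyl)-6-methyl-3-[(2R)-6-methylhept-5-en-2-yl]cyclonon-6-en-1-ol
Conditions: PPTS, MeOH, rt
Reagents that add atoms: none
Why: Mild transacetalisation removes the acetonide while the hindered secondary TBS ether survives.

Step 15
Reactants: 27 macrocyclic diol
Product: 28 (1R,2R,3S,4R,6E)-4-(tert-butyldimethylsilyloxy)-2-[(tert-butyldimethylsilyloxy)methyl]-6-methyl-3-[(2R)-6-methylhept-5-en-2-yl]cyclonon-6-en-1-ol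
Conditions: TBSCl (1.1 equiv), imidazole, CH2Cl2, 0 °C
Reagents that add atoms: tert-butyldimethylsilyl chloride, CC(C)(C)[Si](C)(C)Cl
Why: Silylation is selective for the primary C19 hydroxyl over the hindered secondary C1 hydroxyl.

Step 16
Reactants: 28 secondary alcohol
Product: 29 (2R,3S,4R,6E)-4-(tert-butyldimethylsilyloxy)-2-[(tert-butyldimethylsilyloxy)methyl]-6-methyl-3-[(2R)-6-methylhept-5-en-2-yl]cyclonon-6-en-1-one
Conditions: Dess–Martin periodinane, pyridine, CH2Cl2, 0 °C → rt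
Reagents that add atoms: none
Why: Buffered Dess–Martin oxidation gives the C1 ketone under neutral conditions, so C2 is not epimerised and the β-silyloxy group is not eliminated.

Step 17
Reactants: 29 ketone
Product: 31 (1(9)E,2R,3S,4R,6E)-4-(tert-butyldimethylsilyloxy)-2-[(tert-butyldimethylsilyloxy)methyl]-6-methyl-3-[(2R)-6-methylhept-5-en-2-yl]cyclonona-1(9),6-dien-1-yl triflate, via potassium enolate 30 (not isolated)
Conditions: KHMDS, THF, −78 °C; then Comins' reagent, −78 → −40 °C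
Reagents that add atoms: N-(5-chloropyridin-2-yl)bis(trifluoromethanesulfonimide), FC(F)(F)S(=O)(=O)N(c1ccc(Cl)cn1)S(=O)(=O)C(F)(F)F
Why: Kinetic deprotonation takes the unhindered C9 methylene rather than the tertiary C2–H, and O-triflation traps the enolate; the ring already holding an E-alkene allows only the ring-cis C1=C9 geometry.

Step 18
Reactants: 31 enol triflate
Product: 32 (1(9)E,2R,3S,4R,6E)-4-hydroxy-2-(hydroxymethyl)-6-methyl-3-[(2R)-6-methylhept-5-en-2-yl]cyclonona-1(9),6-dien-1-yl triflate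
Conditions: HF·pyridine, pyridine, THF, 0 °C → rt
Reagents that add atoms: none
Why: Buffered fluoride desilylation removes both TBS ethers; enol triflates and the alkenes are stable to it.

Step 19
Reactants: 32 diol enol triflate
Product: 33 (3aS,4S,5R,7E,10E)-5-hydroxy-7-methyl-4-[(2R)-6-methylhept-5-en-2-yl]-3,3a,4,5,6,9-hexahydro-1H-cyclonona[c]furan-1-one
Conditions: Pd(PPh3)4 (10 mol%), CO (1 atm), Et3N, LiCl, DMF, 60 °C
Reagents that add atoms: carbon monoxide, [C-]#[O+]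
Why: Palladium-catalysed carbonylative lactonisation (oxidative addition, CO insertion, capture of the acyl-palladium by the C19 hydroxyl in a five-membered closure) gives the α-alkylidene γ-butyrolactone with the alkene geometry inherited from the triflate; the C4 hydroxyl could only give a strained bridged lactone.

Step 20
Reactants: 33 hydroxy lactone
Product: 34 (3aS,4S,5R,7E,10E)-7-methyl-4-[(2R)-6-methylhept-5-en-2-yl]-1-oxo-3,3a,4,5,6,9-hexahydro-1H-cyclonona[c]furan-5-yl acetate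
Conditions: Ac2O, pyridine, DMAP (cat.), CH2Cl2, 0 °C → rt
Reagents that add atoms: acetic anhydride, CC(=O)OC(C)=O
Why: DMAP-catalysed acylation of the only free (secondary) alcohol gives the target without touching the lactone or the skipped diene.

## Compound list

1 | (R)-citronellic acid, (3R)-3,7-dimethyloct-6-enoic acid | OC(=O)C[C@H](C)CCC=C(C)C | starting material
2 | (R)-4-benzyloxazolidin-2-one | O=C1N[C@H](Cc2ccccc2)CO1 | starting material
3 | (3R)-3,7-dimethyloct-6-enoic pivalic anhydride | CC(C)(C)C(=O)OC(=O)C[C@H](C)CCC=C(C)C | intermediate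
4 | (4R)-4-benzyl-3-[(3R)-3,7-dimethyloct-6-enoyl]oxazolidin-2-one | O=C(C[C@H](C)CCC=C(C)C)N1[C@H](Cc2ccccc2)COC1=O | intermediate
5 | tert-butyl bromoacetate | CC(C)(C)OC(=O)CBr | starting material
6 | sodium (Z)-enolate of 4 | [Na+].[O-]/C(=C\[C@H](C)CCC=C(C)C)N1[C@H](Cc2ccccc2)COC1=O | intermediate
7 | tert-butyl (3R,4R)-3-{[(4R)-4-benzyl-2-oxooxazolidin-3-yl]carbonyl}-4,8-dimethylnon-7-enoate | CC(C)(C)OC(=O)C[C@@H](C(=O)N1[C@H](Cc2ccccc2)COC1=O)[C@H](C)CCC=C(C)C | intermediate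
8 | tert-butyl (3R,4R)-3-(hydroxymethyl)-4,8-dimethylnon-7-enoate | CC(C)(C)OC(=O)C[C@@H](CO)[C@H](C)CCC=C(C)C | intermediate
9 | tert-butyl (3R,4R)-3-formyl-4,8-dimethylnon-7-enoate | CC(C)(C)OC(=O)C[C@@H](C=O)[C@H](C)CCC=C(C)C | intermediate
10 | allenylboronic acid pinacol ester | C=C=CB1OC(C)(C)C(C)(C)O1 | starting material
11 | tert-butyl (3R,4R)-3-[(1R)-1-hydroxybut-3-yn-1-yl]-4,8-dimethylnon-7-enoate | CC(C)(C)OC(=O)C[C@@H]([C@H](O)CC#C)[C@H](C)CCC=C(C)C | intermediate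
12 | tert-butyl (3R,4R)-3-[(1R)-1-(TBS-oxy)but-3-yn-1-yl]-4,8-dimethylnon-7-enoate | CC(C)(C)OC(=O)C[C@@H]([C@H](O[Si](C)(C)C(C)(C)C)CC#C)[C@H](C)CCC=C(C)C | intermediate
13 | tert-butyl (3R,4R)-3-[(1R,3E)-1-(TBS-oxy)-4-(dimethylalumanyl)-3-methylbut-3-en-1-yl]-4,8-dimethylnon-7-enoate | CC(C)(C)OC(=O)C[C@@H]([C@H](O[Si](C)(C)C(C)(C)C)C/C(C)=C/[Al](C)C)[C@H](C)CCC=C(C)C | intermediate
14 | tert-butyl (3R,4R)-3-[(1R,3E)-1-(TBS-oxy)-4-iodo-3-methylbut-3-en-1-yl]-4,8-dimethylnon-7-enoate | CC(C)(C)OC(=O)C[C@@H]([C@H](O[Si](C)(C)C(C)(C)C)C/C(C)=C/I)[C@H](C)CCC=C(C)C | intermediate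
15 | trimethylsilyl ester of 16 | C[Si](C)(C)OC(=O)C[C@@H]([C@H](O[Si](C)(C)C(C)(C)C)C/C(C)=C/I)[C@H](C)CCC=C(C)C | intermediate
16 | (3R,4R)-3-[(1R,3E)-1-(TBS-oxy)-4-iodo-3-methylbut-3-en-1-yl]-4,8-dimethylnon-7-enoic acid | OC(=O)C[C@@H]([C@H](O[Si](C)(C)C(C)(C)C)C/C(C)=C/I)[C@H](C)CCC=C(C)C | intermediate
17 | (S)-4-benzyloxazolidin-2-one | O=C1N[C@@H](Cc2ccccc2)CO1 | starting material
18 | mixed pivalic anhydride of 16 | CC(C)(C)C(=O)OC(=O)C[C@@H]([C@H](O[Si](C)(C)C(C)(C)C)C/C(C)=C/I)[C@H](C)CCC=C(C)C | intermediate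
19 | (4S)-4-benzyl-3-{(3R,4R)-3-[(1R,3E)-1-(TBS-oxy)-4-iodo-3-methylbut-3-en-1-yl]-4,8-dimethylnon-7-enoyl}oxazolidin-2-one | O=C(C[C@@H]([C@H](O[Si](C)(C)C(C)(C)C)C/C(C)=C/I)[C@H](C)CCC=C(C)C)N1[C@@H](Cc2ccccc2)COC1=O | intermediate
20 | acrolein (prop-2-enal) | C=CC=O | starting material
21 | (Z)-dibutylboron enolate of 19 | CCCCB(CCCC)O/C(=C\[C@@H]([C@H](O[Si](C)(C)C(C)(C)C)C/C(C)=C/I)[C@H](C)CCC=C(C)C)N1[C@@H](Cc2ccccc2)COC1=O | intermediate
22 | (4S)-4-benzyl-3-{(2S,3S,4R)-2-[(1R)-1-hydroxyprop-2-en-1-yl]-3-[(1R,3E)-1-(TBS-oxy)-4-iodo-3-methylbut-3-en-1-yl]-4,8-dimethylnon-7-enoyl}oxazolidin-2-one | O=C([C@H]([C@H](O)C=C)[C@@H]([C@H](O[Si](C)(C)C(C)(C)C)C/C(C)=C/I)[C@H](C)CCC=C(C)C)N1[C@@H](Cc2ccccc2)COC1=O | intermediate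
23 | (2R,3S,4R)-2-[(1R)-1-hydroxyprop-2-en-1-yl]-3-[(1R,3E)-1-(TBS-oxy)-4-iodo-3-methylbut-3-en-1-yl]-4,8-dimethylnon-7-en-1-ol | OC[C@H]([C@H](O)C=C)[C@@H]([C@H](O[Si](C)(C)C(C)(C)C)C/C(C)=C/I)[C@H](C)CCC=C(C)C | intermediate
24 | (4R,5R)-5-[(1E,4R,5S,6R)-4-(TBS-oxy)-1-iodo-2,6,10-trimethylundeca-1,9-dien-5-yl]-2,2-dimethyl-4-vinyl-1,3-dioxane | C=C[C@H]1OC(C)(C)OC[C@H]1[C@@H]([C@H](O[Si](C)(C)C(C)(C)C)C/C(C)=C/I)[C@H](C)CCC=C(C)C | intermediate
25 | 9-{2-[(4R,5R)-5-[(1E,4R,5S,6R)-4-(TBS-oxy)-1-iodo-2,6,10-trimethylundeca-1,9-dien-5-yl]-2,2-dimethyl-1,3-dioxan-4-yl]ethyl}-9-borabicyclo[3.3.1]nonane | B1(CC[C@H]2OC(C)(C)OC[C@H]2[C@@H]([C@H](O[Si](C)(C)C(C)(C)C)C/C(C)=C/I)[C@H](C)CCC=C(C)C)C3CCCC1CCC3 | intermediate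
26 | (1R,2R,3S,4R,6E)-cyclononene acetonide: nine-membered ring C1–C9 with 6-methyl, 6E alkene, 4-O-TBS and 3-[(2R)-6-methylhept-5-en-2-yl]; O1 and O19 bridged by CMe2 (2,2-dimethyl-1,3-dioxane fused at C1–C2) | CC(C)(C)[Si](C)(C)O[C@@H]1C/C(C)=C/CC[C@H]2OC(C)(C)OC[C@H]2[C@@H]1[C@H](C)CCC=C(C)C | intermediate
27 | (1R,2R,3S,4R,6E)-4-(TBS-oxy)-2-(hydroxymethyl)-6-methyl-3-[(2R)-6-methylhept-5-en-2-yl]cyclonon-6-en-1-ol | CC(C)(C)[Si](C)(C)O[C@@H]1C/C(C)=C/CC[C@@H](O)[C@@H](CO)[C@@H]1[C@H](C)CCC=C(C)C | intermediate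
28 | (1R,2R,3S,4R,6E)-4-(TBS-oxy)-2-[(TBS-oxy)methyl]-6-methyl-3-[(2R)-6-methylhept-5-en-2-yl]cyclonon-6-en-1-ol | CC(C)(C)[Si](C)(C)O[C@@H]1C/C(C)=C/CC[C@@H](O)[C@@H](CO[Si](C)(C)C(C)(C)C)[C@@H]1[C@H](C)CCC=C(C)C | intermediate
29 | (2R,3S,4R,6E)-4-(TBS-oxy)-2-[(TBS-oxy)methyl]-6-methyl-3-[(2R)-6-methylhept-5-en-2-yl]cyclonon-6-en-1-one | CC(C)(C)[Si](C)(C)O[C@@H]1C/C(C)=C/CCC(=O)[C@@H](CO[Si](C)(C)C(C)(C)C)[C@@H]1[C@H](C)CCC=C(C)C | intermediate
30 | potassium C1(9)-enolate of 29 (ring-cis enolate alkene) | [K+].CC(C)(C)[Si](C)(C)O[C@@H]1C/C(C)=C/C/C=C(/[O-])[C@@H](CO[Si](C)(C)C(C)(C)C)[C@@H]1[C@H](C)CCC=C(C)C | intermediate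
31 | (1(9)E,2R,3S,4R,6E)-4-(TBS-oxy)-2-[(TBS-oxy)methyl]-6-methyl-3-[(2R)-6-methylhept-5-en-2-yl]cyclonona-1(9),6-dien-1-yl trifluoromethanesulfonate | CC(C)(C)[Si](C)(C)O[C@@H]1C/C(C)=C/C/C=C(/OS(=O)(=O)C(F)(F)F)[C@@H](CO[Si](C)(C)C(C)(C)C)[C@@H]1[C@H](C)CCC=C(C)C | intermediate
32 | (1(9)E,2R,3S,4R,6E)-4-hydroxy-2-(hydroxymethyl)-6-methyl-3-[(2R)-6-methylhept-5-en-2-yl]cyclonona-1(9),6-dien-1-yl trifluoromethanesulfonate | O[C@@H]1C/C(C)=C/C/C=C(/OS(=O)(=O)C(F)(F)F)[C@@H](CO)[C@@H]1[C@H](C)CCC=C(C)C | intermediate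
33 | (3aS,4S,5R,7E,10E)-5-hydroxy-7-methyl-4-[(2R)-6-methylhept-5-en-2-yl]-3,3a,4,5,6,9-hexahydro-1H-cyclonona[c]furan-1-one | O[C@@H]1C/C(C)=C/C/C=C2/C(=O)OC[C@H]2[C@@H]1[C@H](C)CCC=C(C)C | intermediate
34 | (3aS,4S,5R,7E,10E)-7-methyl-4-[(2R)-6-methylhept-5-en-2-yl]-1-oxo-3,3a,4,5,6,9-hexahydro-1H-cyclonona[c]furan-5-yl acetate | CC(=O)O[C@@H]1C/C(C)=C/C/C=C2/C(=O)OC[C@H]2[C@@H]1[C@H](C)CCC=C(C)C | target

## Step count and risks

Total step count: 20. Longest linear sequence: 20 steps (fully linear from 1).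

Steps most likely to fail:

Step 13 (nine-membered ring closure; risk of oligomerisation, protodeboronation or no cyclisation). The fallback sets out from 24 and comes back at 26, and replaces the in situ boron nucleophile by a discrete organozinc. Hydroboration of the vinyl group of 24 with 9-BBN and oxidation with NaBO3 gives the primary alcohol F1. Iodination with I2, PPh3 and imidazole gives the primary iodide F2. Zinc insertion (Zn dust, LiCl, DMA/THF, 40 °C; the alkenyl iodide is inert) gives the alkylzinc iodide F3, which is closed by intramolecular Negishi coupling (Pd2(dba)3, SPhos, slow addition, 2 mM) to 26. The same iodide F2 also allows a nickel-catalysed reductive ring closure.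

Step 17 (regio- and geometry-defined enol triflate in the strained ring; risk of C2 epimerisation or β-elimination of the C19 silyloxy group, and a sluggish carbonylation later). The fallback sets out from 29 and comes back at 33, and avoids both the enolate and the Pd/CO step. Condensation of 29 with 2,4,6-triisopropylbenzenesulfonyl hydrazide gives the trisylhydrazone F4. A Shapiro reaction (n-BuLi 2.2 equiv, THF/TMEDA, −78 → 0 °C) forms the C1 alkenyllithium on the C9 methylene side, and a CO2 quench gives the unsaturated acid F5. HF·pyridine removes both silyl ethers and the C19 hydroxy acid lactonises to 33.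

Step 5 (C4 stereocontrol and reactivity of the hindered α-branched aldehyde). The fallback sets out from 9 and comes back at 12, and builds C4–C5 by an auxiliary-controlled acetate aldol followed by one-carbon homologation. A Nagao acetate aldol of 9 with N-acetyl-(4S)-4-isopropylthiazolidine-2-thione (Sn(OTf)2, N-ethylpiperidine, CH2Cl2, −78 °C; chelated enolate, Re-face attack) gives the aldol adduct F6. TBSOTf and 2,6-lutidine give the silyl ether F7. DIBAL-H at −78 °C releases the auxiliary and gives the aldehyde F8. Ohira–Bestmann homologation (dimethyl (1-diazo-2-oxopropyl)phosphonate, K2CO3, MeOH) returns the alkyne 12.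

## Further compounds

F1 | step 13 | 2-[(4R,5R)-5-[(1E,4R,5S,6R)-4-(TBS-oxy)-1-iodo-2,6,10-trimethylundeca-1,9-dien-5-yl]-2,2-dimethyl-1,3-dioxan-4-yl]ethan-1-ol | OCC[C@H]1OC(C)(C)OC[C@H]1[C@@H]([C@H](O[Si](C)(C)C(C)(C)C)C/C(C)=C/I)[C@H](C)CCC=C(C)C
F2 | step 13 | (4R,5R)-4-(2-iodoethyl)-5-[(1E,4R,5S,6R)-4-(TBS-oxy)-1-iodo-2,6,10-trimethylundeca-1,9-dien-5-yl]-2,2-dimethyl-1,3-dioxane | ICC[C@H]1OC(C)(C)OC[C@H]1[C@@H]([C@H](O[Si](C)(C)C(C)(C)C)C/C(C)=C/I)[C@H](C)CCC=C(C)C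
F3 | step 13 | alkylzinc iodide from F2 | I[Zn]CC[C@H]1OC(C)(C)OC[C@H]1[C@@H]([C@H](O[Si](C)(C)C(C)(C)C)C/C(C)=C/I)[C@H](C)CCC=C(C)C
F4 | step 17 | 2,4,6-triisopropylbenzenesulfonyl hydrazone of 29 (N–N syn to C9) | CC(C)(C)[Si](C)(C)O[C@@H]1C/C(C)=C/CC/C(=N\NS(=O)(=O)c2c(C(C)C)cc(C(C)C)cc2C(C)C)[C@@H](CO[Si](C)(C)C(C)(C)C)[C@@H]1[C@H](C)CCC=C(C)C
F5 | step 17 | (1(9)E,2S,3S,4R,6E)-4-(TBS-oxy)-2-[(TBS-oxy)methyl]-6-methyl-3-[(2R)-6-methylhept-5-en-2-yl]cyclonona-1(9),6-diene-1-carboxylic acid | CC(C)(C)[Si](C)(C)O[C@@H]1C/C(C)=C/C/C=C(/C(=O)O)[C@@H](CO[Si](C)(C)C(C)(C)C)[C@@H]1[C@H](C)CCC=C(C)C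
F6 | step 5 | tert-butyl (3R,4R)-3-{(1R)-1-hydroxy-3-[(4S)-4-isopropyl-2-thioxothiazolidin-3-yl]-3-oxopropyl}-4,8-dimethylnon-7-enoate | CC(C)(C)OC(=O)C[C@@H]([C@H](O)CC(=O)N1[C@@H](C(C)C)CSC1=S)[C@H](C)CCC=C(C)C
F7 | step 5 | tert-butyl (3R,4R)-3-{(1R)-1-(TBS-oxy)-3-[(4S)-4-isopropyl-2-thioxothiazolidin-3-yl]-3-oxopropyl}-4,8-dimethylnon-7-enoate | CC(C)(C)OC(=O)C[C@@H]([C@H](O[Si](C)(C)C(C)(C)C)CC(=O)N1[C@@H](C(C)C)CSC1=S)[C@H](C)CCC=C(C)C
F8 | step 5 | tert-butyl (3R,4R)-3-[(1R)-1-(TBS-oxy)-3-oxopropyl]-4,8-dimethylnon-7-enoate | CC(C)(C)OC(=O)C[C@@H]([C@H](O[Si](C)(C)C(C)(C)C)CC=O)[C@H](C)CCC=C(C)C
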